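**Small charge.** A small charge of E, 0.500 mM against 10 mM of Q, seems to cost the flask a share of its Q before the reaction to Z gets going. I call this the E toll, the charged c_E over the charged c_Q 5.00%. The part of Q missing from Q plus Z reads 5.00% at 5.00 min in Thursday's run, where the toll is the same, and 8.00% at 6.00 min in Tuesday's run, whose toll is 10.0%. Each reading carries a scatter of 1.5 percentage points.

| setting | Thursday's | Wednesday's | Tuesday's | flask |
|---|---|---|---|---|
| Q | 10 mM | 10 mM | 10 mM | 10 mM |
| X | 0.45 equiv | 1.8 equiv | 0.90 equiv | 0.900 equiv |
| E | 0.50 mM | 0.50 mM | 1 mM | 0.500 mM |
| remark | run made earlier | run made earlier | run made earlier |  |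
| time |  |  |  | 30 min |
| volume of the second phase over the first |  |  |  | 2.0 |

- Thursday's (time / min: Z / %, Q / %): 5.00: 3, 92; 10.0: 7, 85; 15.0: 12, 83; 20.0: 14, 79; 25.0: 13, 79; 30.0: 17, 74
- Wednesday's (time / min: Z / %, Q / %): 2.00: 3, 89; 6.00: 15, 76; 10.0: 28, 68; 15.0: 33, 58; 25.0: 43, 39; 30.0: 47, 38
- Tuesday's (time / min: Z / %, Q / %): 6.00: 11, 81; 12.0: 16, 72; 20.0: 25, 64; 25.0: 26, 62; 30.0: 30, 54

(readings scatter by 1.5 percentage points)

- in the second phase: X; everything else is in the first
- charges count per volume of the first phase; a concentration in a rate is the amount of a species over the volume of its own phase; every rate counts per litre of the first phase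
- the earlier runs hold the two phases in the same ratio of volumes as the flask asked about

- amount of Z at 30 min, in percent of the Q charged
- the change that raises the amount of Z at 30 min, in percent of the Q charged most ("none" if none brings more than 2 percentage points) (red / ochre / none)
- amount of Z at 30 min, in percent of the Q charged, after ochre

- red: doubling the amount of X, all else as stated
- ochre: doubling the transfer coefficient of X, all else as stated

**Nearest neighbour.** Tuesday's run has the flask's X, but twice its c_E. It reaches 30% of Z at 30.0 min, which is 33.3% of the Q surviving its toll. A first-order decay with a fixed rate constant takes the same share of whatever it starts from, so I take the same X to convert the same share of the flask's surviving Q. That gives an estimate of 31.7% for the flask, higher than the reading of Tuesday's run, and the flask's toll is smaller. Thursday's and Wednesday's runs share one toll, yet Z runs from 17% to 47% as X goes from 0.45 equiv to 1.8 equiv, so I choose red.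

**The forecast.** It gives 29%, below my figure, with red as the best change and 31% after ochre. On the early gap it says: “This suggests E holds some Q or an intermediate, rather than accelerating the reaction.”

**The result.** The flask gives 31.2% of Z. The best change is red, worth 13 points, and ochre gives 31.5%.

    J ⇌ X, rate k1*([J] - [X]/K1) per volume of the first phase (partition coefficient = 0.770, kL = 0.0200 /s)
    Q + J → Z (k = 0.100 /M/s)
    J + Z → G (k = 0.0500 /M/s)
    Q + E → D (k = 18.0 /M/s)

The turnover of Q + E into D has its midpoint at 0.0652 min, while the half-life of Q by the step to Z is 40 min at 0.888 min, a far longer time. E, the limiting reagent of that side step, stands at 0% of its charge by 3.00 min, and D holds 5.00% of the Q charged at 30.0 min, against the toll of 5.00%. The neighbour charged with 40 mM of Q has a toll of 1.25%, and its D stands at 1.25%.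

All runs stem from a simulated flask from invented constants; noise was put on by code.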